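(The data were generated by integration on assumed constants; the scatter is artificial.)

The constants were hidden, so I went for the one the runs show: how fast free catalyst removes starting material, treated as pseudo-first-order at a fixed starting material charge.

| flask | starting material | free catalyst | remark | time |
|---|---|---|---|---|
| alder | 0.40 M | 0.40 mM (in portions, 2) | run made earlier; portions every 10 h |  |
| ash | 0.60 M | 0.40 mM (in portions, 2) | run made earlier; portions every 10 h |  |
| cedar | 0.80 M | 0.80 mM (in portions, 2) | run made earlier; portions every 10 h |  |
| flask | 0.80 M | 0.40 mM (in portions, 2) | the portions of free catalyst follow each other after 10 h, the first at the start | 20 h |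

- alder (time / h: target / %, over-reaction product / %): 1.50: 10.8, 1.5; 3.00: 18.3, 6.1; 6.00: 24.5, 18.0; 10.0: 24.9, 36.2; 20.0: 15.4, 79.2
- ash (time / h: target / %, over-reaction product / %): 2.00: 12.4, 3.0; 5.00: 21.6, 12.3; 10.0: 24.1, 34.4; 15.0: 25.1, 59.9; 20.0: 16.1, 78.7
- cedar (time / h: target / %, over-reaction product / %): 1.50: 18.0, 3.0; 3.00: 28.3, 9.2; 6.00: 35.0, 27.8; 10.0: 30.3, 52.6; 20.0: 9.2, 90.7

(readings scatter by 0.3 percentage points)

- what was read earlier has a scatter of 0.3 percentage points, one standard deviation
- a reading or a percentage of target counts all its forms, free or not

* target present at 20 h, in percent of the starting material charged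
* over-reaction product present at 20 h, in percent of the starting material charged

The flask's 21.6 M·s is the quantity I carried: the dose, charged free catalyst concentration summed over the hours since its addition. Alder's dose of 21.6 M·s and ash's of 21.6 M·s match it.

Cedar was charged with the flask's 0.80 M of starting material. By 10.0 h it had taken 14.4 M·s, and the unread remainder, which I took as starting material, stood at 17.1%. One constant slope then gave the flask 7.07% at 20 h.

At 6.00 h, after 8.64 M·s, cedar's remainder was 37.2%. That slope was the weak link: per unit of dose, cedar's remainder fell faster after 6.00 h than before it. Continuing from cedar's later stretch gave me 6.47% instead.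

For target I stepped on from alder and ash, equal steps in starting material at equal dose, to 16.8%. The balance left 76.7% over-reaction product.

The forecast, made separately, said 16.2% target and 77.6% over-reaction product, holding that “The first step scales with catalyst but is mildly damped by starting material”.

The flask gave 16.8% target and 77.0% over-reaction product.

    starting material + free catalyst ⇌ catalyst intermediate A (K = 0.570 M⁻¹, k = 21.0 M⁻¹ min⁻¹)
    catalyst intermediate A ⇌ catalyst intermediate B (K = 1.00, k = 100 min⁻¹)
    catalyst intermediate B → free catalyst + target (k = 37.0 min⁻¹)
    crystals ⇌ target, rate k4*(cs4 - [target]) while solid is left; crystals form when [target] > cs4 (solubility = 0.290 M, k = 0.210 min⁻¹)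
    target → over-reaction product (k = 0.00310 min⁻¹)

The flask ended at 6.3% starting material, against my 6.47%. A neighbour charged with 1.0 × 10⁻⁴ M of free catalyst, in the same portions, took 5.40 M·s, a quarter of the flask's dose. This is less than cedar's dose at 6.00 h, so I used cedar's early stretch, which gives 53.9% starting material. The neighbour ended at 55.1% starting material.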